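**Assumption (one line):** the SMILES is taken literally, i.e. a trans-fused 5α-H,10β-CH3 labdane with the C9 side chain α (H-9 β), 6β-OBz, 7α-OH and the 4β (C19) acid. Labdane numbering is used for all bicyclic compounds (β = face of the C10 methyl; in hydrindanes 8–10, C8 is bonded directly to C10), and the ligand antipode in step 3 is the one that gives the drawn enantiomer.

## Retrosynthetic overview

1. Target ⇐ diol lactone 22: the 19,6β-lactone is opened and O6 benzoylated at the end; the (E)-allylic alcohol comes from a terminal alkyne by carboalumination.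
2. 6β-O/7α-OH ⇐ α-epoxide of Δ6-8-enone 17, opened at C6 by the axial C19 ester; C9 chain ⇐ α-face α′-alkylation of enone 13.
3. Ring B ⇐ one-carbon ring expansion of methylidene hydrindane 10 (1,2-shift of C10 from C8 to the exocyclic CH2) – key step.
4. Ring A with C4 and C10 ⇐ enantioselective desymmetrising Cu–H reductive aldol cyclisation of enoate-dione 7 (from 2-methylcyclopentane-1,3-dione, acrolein, methyl 2-bromopropanoate).
5. Ring order: cyclopentane (bought) → ring A (aldol) → ring B (5→6 expansion) → temporary γ-lactone.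

## Route

Step 1
Reactants: 1 2-methylcyclopentane-1,3-dione; 2 acrolein
Product: 3 3-(1-methyl-2,5-dioxocyclopentyl)propanal
Conditions: H2O, 20 °C
Reagents that add atoms: none
Why: Uncatalysed Michael addition of the enolised 1,3-dione to acrolein in water gives the C-alkylated 2,2-disubstituted dione (no stereocentre).

Step 2
Reactants: 3 3-(1-methyl-2,5-dioxocyclopentyl)propanal; 4 methyl 2-bromopropanoate
Product: 7 methyl (E)-2-methyl-5-(1-methyl-2,5-dioxocyclopentyl)pent-2-enoate, via phosphonium bromide 5 (not isolated), via phosphorus ylide 6 (not isolated)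
Conditions: PPh3, sat. aq. NaHCO3, 20 °C
Reagents that add atoms: none
Why: The stabilised α-methyl ylide formed in situ reacts only with the aldehyde (not the hindered ketones) and gives the (E)-trisubstituted enoate (Wittig reaction).

Step 3
Reactants: 7 methyl (E)-2-methyl-5-(1-methyl-2,5-dioxocyclopentyl)pent-2-enoate
Product: 9 methyl 3a-hydroxy-4,7a-dimethyl-1-oxooctahydro-1H-indene-4-carboxylate (cis-fused; 5β-OH; 10β-CH3; 4β-CO2Me), via silyl ether 8 (not isolated)
Conditions: Cu(OAc)2·H2O (5 mol %), (R)-DTBM-SEGPHOS (5.5 mol %), PhMe2SiH, toluene, −40 → 0 °C; then HF·pyridine, THF, 0 °C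
Reagents that add atoms: none
Why: Proposed new method: a bisphosphine-ligated copper hydride delivers hydride to C3 of the α-methyl enoate and the resulting fully substituted copper ester enolate is held by the three-carbon tether over one of the two enantiotopic ketones, so the chiral ligand selects the carbonyl (fixing C10), the tether enforces cis fusion (OH cis to the angular methyl) and the closed six-membered Zimmerman–Traxler transition state places CO2Me cis to the new C–O bond (fixing C4 with the ester on the C10-methyl face), with Si–H/O–Cu σ-bond metathesis regenerating Cu–H; the closest known reaction type is the enantioselective Cu–H reductive aldol cyclisation of α-unsubstituted enoates tethered to 2-methylcycloalkane-1,3-diones, which has not been shown for α-substituted enoates that build an all-carbon quaternary centre.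

Step 4
Reactants: 9 methyl 3a-hydroxy-4,7a-dimethyl-1-oxooctahydro-1H-indene-4-carboxylate
Product: 10 methyl 3a-hydroxy-4,7a-dimethyl-1-methylideneoctahydro-1H-indene-4-carboxylate
Conditions: Zn, CH2Br2, TiCl4, THF–CH2Cl2, 0 → 20 °C
Reagents that add atoms: dibromomethane, BrCBr
Why: The non-basic zinc–titanium methylenation (Lombardo–Takai) converts the hindered ketone to the exocyclic alkene without retro-aldol cleavage of the tertiary aldol (no new stereocentre).

Step 5
Reactants: 10 methyl 3a-hydroxy-4,7a-dimethyl-1-methylideneoctahydro-1H-indene-4-carboxylate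
Product: 11 methyl 5β-hydroxy-4α,10β-dimethyl-8-oxodecalin-4β-carboxylate (cis-fused)
Conditions: PhI(OH)OTs, MeOH–H2O 95:5, 0 → 20 °C
Reagents that add atoms: [hydroxy(tosyloxy)iodo]benzene, OI(OS(=O)(=O)c1ccc(C)cc1)c1ccccc1
Why: Key ring expansion: trivalent iodine adds to the terminal CH2 and, as iodobenzene leaves that primary carbon, the electron-richer fully substituted C10 migrates from C8 to C9 with retention and in preference to the C7 methylene, giving the six-membered ring B ketone (oxidative 1,2-alkyl shift of the methylidenecycloalkane-to-cycloalkanone type).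

Step 6
Reactants: 11 methyl 5β-hydroxy-4α,10β-dimethyl-8-oxodecalin-4β-carboxylate
Product: 13 methyl 4α,10β-dimethyl-8-oxo-5αH-decal-6-ene-4β-carboxylate (trans-fused), via deconjugated alkene 12 (not isolated)
Conditions: Burgess reagent, benzene, 50 °C; then DBU (0.2 equiv), CH2Cl2, 20 °C
Reagents that add atoms: none
Why: syn-Elimination of the tertiary C5 sulfamate can only go towards C6, and base then moves the β,γ-alkene into conjugation through the dienolate, which is protonated at C5 on the α face opposite the axial C10 methyl and C19 ester to give the trans ring fusion (Burgess dehydration, then alkene isomerisation).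

Step 7
Reactants: 14 but-3-yn-1-ol
Product: 15 but-3-yn-1-yl trifluoromethanesulfonate
Conditions: Tf2O, pyridine, CH2Cl2, −78 → −20 °C
Reagents that add atoms: triflic anhydride, O=S(=O)(OS(=O)(=O)C(F)(F)F)C(F)(F)F
Why: O-Sulfonylation of the primary alcohol gives an electrophile reactive enough to alkylate a hindered enolate without elimination (sulfonate ester formation).

Step 8
Reactants: 13 methyl 4α,10β-dimethyl-8-oxo-5αH-decal-6-ene-4β-carboxylate; 15 but-3-yn-1-yl trifluoromethanesulfonate
Product: 17 methyl 9α-(but-3-yn-1-yl)-4α,10β-dimethyl-8-oxo-5αH,9βH-decal-6-ene-4β-carboxylate, via lithium dienolate 16 (not isolated)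
Conditions: LiN(SiMe3)2, THF, −78 °C; then 15, −78 → −40 °C
Reagents that add atoms: none
Why: Kinetic α′-deprotonation at C9 gives the cross-conjugated dienolate, which is alkylated axially on the α face, anti to the adjacent axial C10 methyl, setting the 9α chain and 9β-H (α′-alkylation of an enone enolate).

Step 9
Reactants: 17 methyl 9α-(but-3-yn-1-yl)-4α,10β-dimethyl-8-oxo-5αH,9βH-decal-6-ene-4β-carboxylate
Product: 19 7α-hydroxy-8-oxo-15,16-dinor-9βH-labd-13-yn-19,6β-olide, via epoxy ketone 18 (not isolated)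
Conditions: DMDO, acetone, 0 → 20 °C; evaporate; CSA (10 mol %), wet CH2Cl2, 20 °C
Reagents that add atoms: dimethyldioxirane, CC1(C)OO1; water, O
Why: The dioxirane epoxidises the enone from the α face (the β face at C6 is blocked by the syn-axial C10 methyl and C19 ester), and acid then lets the axial C19 ester carbonyl open the epoxide at C6 from the β face with inversion (trans-diaxial, 5-exo), losing methanol to give the 19,6β-lactone and the 7α-hydroxyl (epoxidation, then epoxy-ester lactonisation).

Step 10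
Reactants: 19 7α-hydroxy-8-oxo-15,16-dinor-9βH-labd-13-yn-19,6β-olide
Product: 20 7α-hydroxy-15,16-dinor-9βH-labd-8(17)-en-13-yn-19,6β-olide
Conditions: Zn, CH2Br2, TiCl4, THF–CH2Cl2, 0 → 20 °C
Reagents that add atoms: dibromomethane, BrCBr
Why: The Lewis-acidic, non-basic methylenation tolerates the lactone and free alcohol and avoids enolisation at C9 or β-elimination of the C6 acyloxy group, so C7 and C9 stay intact (Lombardo–Takai methylenation).

Step 11
Reactants: 20 7α-hydroxy-15,16-dinor-9βH-labd-8(17)-en-13-yn-19,6β-olide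
Product: 22 7α,15-dihydroxy-9βH-labda-8(17),13E-dien-19,6β-olide, via alkenylalane 21 (not isolated)
Conditions: AlMe3 (4 equiv), Cp2ZrCl2 (0.3 equiv), CH2Cl2, 0 → 20 °C; then (CH2O)n, THF, 20 °C; aq. potassium sodium tartrate
Reagents that add atoms: trimethylaluminium, C[Al](C)C; paraformaldehyde (as formaldehyde), C=O
Why: Zirconium-catalysed syn-methylalumination of the terminal alkyne puts CH3 on C13 and aluminium on C14, and hydroxymethylation of the alkenylalane with retention gives only the (E)-allylic alcohol (Negishi carboalumination).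

Step 12
Reactants: 22 7α,15-dihydroxy-9βH-labda-8(17),13E-dien-19,6β-olide
Product: 23 7α,15-bis(tert-butyldimethylsilyloxy)-9βH-labda-8(17),13E-dien-19,6β-olide
Conditions: TBSOTf, 2,6-lutidine, CH2Cl2, −40 → 0 °C
Reagents that add atoms: tert-butyldimethylsilyl triflate, CC(C)(C)[Si](C)(C)OS(=O)(=O)C(F)(F)F
Why: Both free hydroxyls are capped so that only O6 can be acylated after lactone opening (silyl ether protection).

Step 13
Reactants: 23 7α,15-bis(tert-butyldimethylsilyloxy)-9βH-labda-8(17),13E-dien-19,6β-olide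
Product: 26 6β-benzoyloxy-7α,15-bis(tert-butyldimethylsilyloxy)-9βH-labda-8(17),13E-dien-19-oic acid, via potassium carboxylate 24 (not isolated), via dipotassium alkoxide carboxylate 25 (not isolated)
Conditions: KOH, dioxane–H2O, 80 °C; concentrate, azeotrope with toluene; KH, THF, 0 °C; BzCl, −78 → 0 °C; cold 0.5 M HCl
Reagents that add atoms: potassium hydroxide, [K+].[OH-]; benzoyl chloride, O=C(Cl)c1ccccc1
Why: Hydroxide opens the lactone, the axial 6β-alkoxide made with KH is acylated before the carboxylate can be activated towards relactonisation, and acid work-up frees the C19 acid (saponification, then O-acylation of an alkoxide; no stereocentre is touched).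

Step 14
Reactants: 26 6β-benzoyloxy-7α,15-bis(tert-butyldimethylsilyloxy)-9βH-labda-8(17),13E-dien-19-oic acid
Product: 27 6β-benzoyloxy-7α,15-dihydroxy-9βH-labda-8(17),13E-dien-19-oic acid (CNP0149011.1)
Conditions: HF·pyridine, pyridine–THF, 0 → 20 °C
Reagents that add atoms: none
Why: Buffered fluoride removes both silyl ethers without touching the benzoate, the acid or the allylic alcohols (desilylation).

## Compound list

1 | 2-methylcyclopentane-1,3-dione | CC1C(=O)CCC1=O | starting material
2 | acrolein | C=CC=O | starting material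
3 | 3-(1-methyl-2,5-dioxocyclopentyl)propanal | O=CCCC1(C)C(=O)CCC1=O | intermediate
4 | methyl 2-bromopropanoate (racemic) | COC(=O)C(C)Br | starting material
5 | (1-methoxy-1-oxopropan-2-yl)triphenylphosphonium bromide | COC(=O)C(C)[P+](c1ccccc1)(c1ccccc1)c1ccccc1.[Br-] | intermediate
6 | methyl 2-(triphenylphosphoranylidene)propanoate | COC(=O)C(C)=P(c1ccccc1)(c1ccccc1)c1ccccc1 | intermediate
7 | methyl (E)-2-methyl-5-(1-methyl-2,5-dioxocyclopentyl)pent-2-enoate | COC(=O)/C(C)=C/CCC1(C)C(=O)CCC1=O | intermediate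
8 | 3a-O-dimethylphenylsilyl ether of 9 | O=C1[C@@]2(C)CCC[C@](C)(C(=O)OC)[C@@]2(O[Si](C)(C)c3ccccc3)CC1 | intermediate
9 | methyl 3a-hydroxy-4,7a-dimethyl-1-oxooctahydro-1H-indene-4-carboxylate; cis-fused; 3a-OH, 7a-CH3 and CO2Me on one face (5β-OH, 10β-CH3, 4β-CO2Me, 4α-CH3, C8 ketone) | O=C1[C@@]2(C)CCC[C@](C)(C(=O)OC)[C@@]2(O)CC1 | intermediate
10 | methyl 3a-hydroxy-4,7a-dimethyl-1-methylideneoctahydro-1H-indene-4-carboxylate (configuration as 9) | C=C1[C@@]2(C)CCC[C@](C)(C(=O)OC)[C@@]2(O)CC1 | intermediate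
11 | methyl 5β-hydroxy-4α,10β-dimethyl-8-oxodecalin-4β-carboxylate (cis-fused; ring B C5–C6–C7–C8(=O)–C9–C10) | O=C1C[C@@]2(C)CCC[C@](C)(C(=O)OC)[C@@]2(O)CC1 | intermediate
12 | methyl 4α,10β-dimethyl-8-oxodecal-5-ene-4β-carboxylate | O=C1C[C@@]2(C)CCC[C@](C)(C(=O)OC)C2=CC1 | intermediate
13 | methyl 4α,10β-dimethyl-8-oxo-5αH-decal-6-ene-4β-carboxylate (trans-fused) | O=C1C[C@@]2(C)CCC[C@](C)(C(=O)OC)[C@@H]2C=C1 | intermediate
14 | but-3-yn-1-ol | C#CCCO | starting material
15 | but-3-yn-1-yl trifluoromethanesulfonate | C#CCCOS(=O)(=O)C(F)(F)F | intermediate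
16 | lithium dienolate of 13 (OLi on C8; C8=C9 and C6=C7) | [O-]C1=C[C@@]2(C)CCC[C@](C)(C(=O)OC)[C@@H]2C=C1.[Li+] | intermediate
17 | methyl 9α-(but-3-yn-1-yl)-4α,10β-dimethyl-8-oxo-5αH,9βH-decal-6-ene-4β-carboxylate | O=C1[C@@H](CCC#C)[C@@]2(C)CCC[C@](C)(C(=O)OC)[C@@H]2C=C1 | intermediate
18 | 6α,7α-epoxide of 17 | O=C1[C@@H](CCC#C)[C@@]2(C)CCC[C@](C)(C(=O)OC)[C@@H]2[C@H]3O[C@@H]13 | intermediate
19 | 7α-hydroxy-8-oxo-15,16-dinor-9βH-labd-13-yn-19,6β-olide (γ-lactone C19–O–C6) | O=C1[C@@H](CCC#C)[C@@]2(C)CCC[C@]3(C)C(=O)O[C@@H]([C@H]23)[C@H]1O | intermediate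
20 | 7α-hydroxy-15,16-dinor-9βH-labd-8(17)-en-13-yn-19,6β-olide | C=C1[C@@H](CCC#C)[C@@]2(C)CCC[C@]3(C)C(=O)O[C@@H]([C@H]23)[C@H]1O | intermediate
21 | (13E)-14-dimethylalanyl alkene with 7-O-AlMe2 (carboalumination adduct of 20) | C=C1[C@@H](CC/C(C)=C/[Al](C)C)[C@@]2(C)CCC[C@]3(C)C(=O)O[C@@H]([C@H]23)[C@H]1O[Al](C)C | intermediate
22 | 7α,15-dihydroxy-9βH-labda-8(17),13E-dien-19,6β-olide | C=C1[C@@H](CC/C(C)=C/CO)[C@@]2(C)CCC[C@]3(C)C(=O)O[C@@H]([C@H]23)[C@H]1O | intermediate
23 | 7α,15-bis(tert-butyldimethylsilyloxy)-9βH-labda-8(17),13E-dien-19,6β-olide | C=C1[C@@H](CC/C(C)=C/CO[Si](C)(C)C(C)(C)C)[C@@]2(C)CCC[C@]3(C)C(=O)O[C@@H]([C@H]23)[C@H]1O[Si](C)(C)C(C)(C)C | intermediate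
24 | potassium 7α,15-bis(tert-butyldimethylsilyloxy)-6β-hydroxy-9βH-labda-8(17),13E-dien-19-oate | C=C1[C@@H](CC/C(C)=C/CO[Si](C)(C)C(C)(C)C)[C@@]2(C)CCC[C@](C)(C(=O)[O-])[C@@H]2[C@H](O)[C@H]1O[Si](C)(C)C(C)(C)C.[K+] | intermediate
25 | dipotassium 6β-oxido analogue of 24 | C=C1[C@@H](CC/C(C)=C/CO[Si](C)(C)C(C)(C)C)[C@@]2(C)CCC[C@](C)(C(=O)[O-])[C@@H]2[C@H]([O-])[C@H]1O[Si](C)(C)C(C)(C)C.[K+].[K+] | intermediate
26 | 6β-benzoyloxy-7α,15-bis(tert-butyldimethylsilyloxy)-9βH-labda-8(17),13E-dien-19-oic acid | C=C1[C@@H](CC/C(C)=C/CO[Si](C)(C)C(C)(C)C)[C@@]2(C)CCC[C@](C)(C(=O)O)[C@@H]2[C@H](OC(=O)c2ccccc2)[C@H]1O[Si](C)(C)C(C)(C)C | intermediate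
27 | 6β-benzoyloxy-7α,15-dihydroxy-9βH-labda-8(17),13E-dien-19-oic acid (CNP0149011.1) | C=C1[C@@H](CC/C(C)=C/CO)[C@@]2(C)CCC[C@](C)(C(=O)O)[C@@H]2[C@H](OC(=O)c2ccccc2)[C@H]1O | target

## Step count and risks

Total steps: 14. Longest linear sequence: 13 (steps 1–6 and 8–14; step 7 is a one-step side branch).

Three steps most likely to fail:

**Step 3 (proposed new step).** The α-methyl enoate may reduce slowly, or the congested aldol may close with poor selectivity. The fallback introduces the C4 methyl after a known cyclisation. It sets out from aldehyde 3. The same aqueous one-pot Wittig reaction with methyl bromoacetate and PPh3 gives methyl (E)-5-(1-methyl-2,5-dioxocyclopentyl)pent-2-enoate F1. The established Cu(OAc)2·H2O/chiral bisphosphine/silane desymmetrising reductive aldol cyclisation of this α-unsubstituted enoate gives methyl 3a-hydroxy-7a-methyl-1-oxooctahydro-1H-indene-4-carboxylate F2 (cis-fused, OH, 7a-CH3 and CO2Me on one face, C4–H). Zn/CH2Br2/TiCl4 methylenation gives methyl 3a-hydroxy-7a-methyl-1-methylideneoctahydro-1H-indene-4-carboxylate F3. Fráter–Seebach alkylation of its dianion (LiN(i-Pr)2, 2.2 equiv, THF, −78 → −20 °C, then MeI) brings the methyl in anti to the C5 alkoxide, on the α face, and comes back to the route at compound 10.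

**Step 5 (key ring expansion).** The C7 methylene might migrate instead of C10, or solvent might simply add across the alkene. The fallback uses a sulfur-stabilised carbanion homologation, where migration of the more substituted carbon is the usual outcome. It sets out from ketone 9. Bis(phenylthio)methyllithium (CH2(SPh)2, n-BuLi, THF, −78 °C, 2.2 equiv) adds to C8 to give methyl 1-[bis(phenylthio)methyl]-1,3a-dihydroxy-4,7a-dimethyloctahydro-1H-indene-4-carboxylate F4. CuOTf with i-Pr2NEt in benzene (45–78 °C) ionises one C–S bond and triggers the 1,2-shift of C10, giving methyl 5β-hydroxy-4α,10β-dimethyl-8-oxo-9-(phenylthio)decalin-4β-carboxylate F5. Al(Hg) in wet THF removes the sulfur and comes back to the route at compound 11.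

**Step 13 (lactone to 6-O-benzoate acid).** Activation of the C19 carboxylate by BzCl could cause relactonisation faster than acylation of the hindered 6β-oxygen. The fallback caps the carboxylate first by alkylation, which does not activate C19. It sets out from lactone 23. KOH (aq. dioxane, 80 °C) gives carboxylate 24 as in the main route, and allyl bromide in DMF gives allyl 7α,15-bis(tert-butyldimethylsilyloxy)-6β-hydroxy-9βH-labda-8(17),13E-dien-19-oate F6. BzCl/DMAP/pyridine (or benzoyl triflate at −40 °C) gives allyl 6β-benzoyloxy-7α,15-bis(tert-butyldimethylsilyloxy)-9βH-labda-8(17),13E-dien-19-oate F7. Pd(PPh3)4 with morpholine removes the allyl group and comes back to the route at compound 26.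

## Further compounds

F1 | step 3 | methyl (E)-5-(1-methyl-2,5-dioxocyclopentyl)pent-2-enoate | COC(=O)/C=C/CCC1(C)C(=O)CCC1=O
F2 | step 3 | methyl 3a-hydroxy-7a-methyl-1-oxooctahydro-1H-indene-4-carboxylate (cis-fused; OH, 7a-CH3 and CO2Me on one face) | O=C1[C@@]2(C)CCC[C@H](C(=O)OC)[C@@]2(O)CC1
F3 | step 3 | methyl 3a-hydroxy-7a-methyl-1-methylideneoctahydro-1H-indene-4-carboxylate (configuration as F2) | C=C1[C@@]2(C)CCC[C@H](C(=O)OC)[C@@]2(O)CC1
F4 | step 5 | methyl 1-[bis(phenylthio)methyl]-1,3a-dihydroxy-4,7a-dimethyloctahydro-1H-indene-4-carboxylate (C1 epimers) | OC1(C(Sc3ccccc3)Sc3ccccc3)[C@@]2(C)CCC[C@](C)(C(=O)OC)[C@@]2(O)CC1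
F5 | step 5 | methyl 5β-hydroxy-4α,10β-dimethyl-8-oxo-9-(phenylthio)decalin-4β-carboxylate (C9 epimers) | O=C1C(Sc3ccccc3)[C@@]2(C)CCC[C@](C)(C(=O)OC)[C@@]2(O)CC1
F6 | step 13 | allyl 7α,15-bis(tert-butyldimethylsilyloxy)-6β-hydroxy-9βH-labda-8(17),13E-dien-19-oate | C=C1[C@@H](CC/C(C)=C/CO[Si](C)(C)C(C)(C)C)[C@@]2(C)CCC[C@](C)(C(=O)OCC=C)[C@@H]2[C@H](O)[C@H]1O[Si](C)(C)C(C)(C)C
F7 | step 13 | allyl 6β-benzoyloxy-7α,15-bis(tert-butyldimethylsilyloxy)-9βH-labda-8(17),13E-dien-19-oate | C=C1[C@@H](CC/C(C)=C/CO[Si](C)(C)C(C)(C)C)[C@@]2(C)CCC[C@](C)(C(=O)OCC=C)[C@@H]2[C@H](OC(=O)c2ccccc2)[C@H]1O[Si](C)(C)C(C)(C)C
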